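The route rests on disconnecting the C3–OH bond of the upper chromanone (flavonoid numbering; lower flavonol primed). The last step, an enzymatic C–H hydroxylation, exploits the tertiary C3–H of ring C, alpha to the C4 ketone and geminal to the ether oxygen O7′. In one operation it forms the C3–O bond with retention and selects one enantiomer of the racemic, cis-fused 3-deoxy pentacycle, fixing C2 and C3. That precursor is a masked 2-aroylbenzofuran and cannot be reached by an equilibrium oxa-Michael closure. It is therefore built with a benzyl ester blocking C3 and released, together with all phenols, by neutral hydrogenolysis and decarboxylation.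

Key step: step 12

Remarks and assumptions:
- Locants: upper chromanone atoms are unprimed (rings A and C, ring B at C2); lower flavonol atoms are primed, and its aryl ring is called ring B′.
- It is assumed that a variant of a plant flavanone 3-hydroxylase that accepts 24 can be obtained by directed evolution.
- Compound 24 is expected to be unstable to base and acid, because loss of the O1 phenoxide together with H3 aromatises the furan ring. It is therefore generated under neutral conditions and used at once.
- For the same reason the enantiomer left by the enzyme is not expected to racemise, so the resolution is treated as a plain kinetic one.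

Step 1
Reactants: 1 kaempferol; 2 benzyl bromide
Product: 3 tetra-O-benzylkaempferol
Conditions: BnBr (6 equiv), K2CO3, DMF, 80 °C
Reagents that add atoms: benzyl bromide, BrCc1ccccc1
Why: Williamson etherification under forcing conditions should alkylate all four hydroxyl groups, the hydrogen-bonded 5-OH included, and the 5-alkoxy group is what later steers electrophiles to C8.

Step 2
Reactants: 3 tetra-O-benzylkaempferol; 4 iodine
Product: 5 8-iodo-tetra-O-benzylkaempferol
Conditions: I2, CF3CO2Ag, CH2Cl2, 0 °C to rt
Reagents that add atoms: iodine, II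
Why: Electrophilic aromatic iodination with silver-activated iodine should enter C8, the position that 5,7-dialkoxyflavones offer to iodonium reagents because it is ortho to the 7-alkoxy group and to the ring oxygen, while the benzyl and 4-benzyloxyphenyl rings are far less activated.

Step 3
Reactants: 5 8-iodo-tetra-O-benzylkaempferol; 6 4-(benzyloxy)phenylboronic acid; 7 carbon monoxide
Product: 8 8-[4-(benzyloxy)benzoyl]-tetra-O-benzylkaempferol
Conditions: CO (4 bar), [1,3-bis(2,6-diisopropylphenyl)imidazol-2-ylidene](3-chloropyridine)palladium dichloride (3 mol %), Cs2CO3, chlorobenzene, 80 °C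
Reagents that add atoms: carbon monoxide, [C-]#[O+]; 4-(benzyloxy)phenylboronic acid, OB(O)c1ccc(OCc2ccccc2)cc1
Why: A carbonylative Suzuki–Miyaura coupling (oxidative addition, CO insertion, transmetalation, reductive elimination) should give the diaryl ketone, since a bulky N-heterocyclic carbene ligand is the established remedy for doubly ortho-substituted aryl iodides and CO insertion outruns direct biaryl coupling at such hindered centres.

Step 4
Reactants: 8 8-[4-(benzyloxy)benzoyl]-tetra-O-benzylkaempferol
Product: 9 8-[4-(benzyloxy)benzoyl]-3-(benzyloxy)-2-[4-(benzyloxy)phenyl]-5,7-dihydroxy-4H-chromen-4-one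
Conditions: BCl3 (2.2 equiv), CH2Cl2, −78 °C; then H2O
Reagents that add atoms: none
Why: Chelation-controlled ether cleavage should remove only the two benzyl groups that can form a six-membered boron chelate with a ketone (O5 with C4=O, O7 with the 8-aroyl carbonyl), while the 3-O-benzyl group, which could form only a five-membered chelate, and the remote ethers are expected to survive at low temperature.

Step 5
Reactants: 10 2′,4′,6′-trihydroxyacetophenone; 2 benzyl bromide
Product: 11 1-[2,4-bis(benzyloxy)-6-hydroxyphenyl]ethan-1-one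
Conditions: BnBr (2.1 equiv), K2CO3, acetone, reflux
Reagents that add atoms: benzyl bromide, BrCc1ccccc1
Why: Williamson etherification should stop at the diether because the last hydroxyl group is tied up in a hydrogen bond to the acetyl carbonyl.

Step 6
Reactants: 11 1-[2,4-bis(benzyloxy)-6-hydroxyphenyl]ethan-1-one; 12 chloromethyl methyl ether
Product: 13 1-[2,4-bis(benzyloxy)-6-(methoxymethoxy)phenyl]ethan-1-one
Conditions: MOMCl, K2CO3, DMF, rt
Reagents that add atoms: chloromethyl methyl ether, COCCl
Why: Acetal (MOM) protection of the chelated phenol with the highly reactive chloromethyl ether masks the future O1 so that it cannot lactonise onto the ester introduced next, and it stays orthogonal to the benzyl groups.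

Step 7
Reactants: 13 1-[2,4-bis(benzyloxy)-6-(methoxymethoxy)phenyl]ethan-1-one; 14 dibenzyl carbonate
Product: 15 benzyl 3-[2,4-bis(benzyloxy)-6-(methoxymethoxy)phenyl]-3-oxopropanoate
Conditions: NaH, (BnO)2CO, THF, reflux; then H2O
Reagents that add atoms: dibenzyl carbonate, O=C(OCc1ccccc1)OCc1ccccc1
Why: A crossed Claisen condensation of the methyl ketone enolate with the carbonate, driven by deprotonation of the product, should give the β-keto benzyl ester.

Step 8
Reactants: 15 benzyl 3-[2,4-bis(benzyloxy)-6-(methoxymethoxy)phenyl]-3-oxopropanoate; 16 N-bromosuccinimide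
Product: 18 benzyl 2-bromo-3-[2,4-bis(benzyloxy)-6-(methoxymethoxy)phenyl]-3-oxopropanoate (racemic), via sodium enolate 17 (not isolated)
Conditions: NaH, THF, 0 °C; then NBS, −78 °C
Reagents that add atoms: N-bromosuccinimide, O=C1CCC(=O)N1Br
Why: Electrophilic α-bromination of the preformed enolate at low temperature should outrun bromination of the electron-rich ring, and the new stereocentre is racemic and of no consequence.

Step 9
Reactants: 9 8-[4-(benzyloxy)benzoyl]-3-(benzyloxy)-2-[4-(benzyloxy)phenyl]-5,7-dihydroxy-4H-chromen-4-one; 18 benzyl 2-bromo-3-[2,4-bis(benzyloxy)-6-(methoxymethoxy)phenyl]-3-oxopropanoate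
Product: 20 dihydrofuranol aldol adduct (two racemic diastereomers), via aryloxy keto ester 19 (not isolated)
Conditions: K2CO3 (1.1 equiv), DMF, 0 °C to rt
Reagents that add atoms: benzyl 2-bromo-3-[2,4-bis(benzyloxy)-6-(methoxymethoxy)phenyl]-3-oxopropanoate, O=C(C(Br)C(=O)OCc1ccccc1)c1c(OCOC)cc(OCc2ccccc2)cc1OCc1ccccc1
Why: SN2 O-alkylation of the more acidic 7-phenoxide (the 5-OH stays locked in its hydrogen bond to C4′=O) is followed by intramolecular aldol addition of the doubly stabilised carbanion to the neighbouring diaryl ketone, the interrupted Rap–Stoermer (Feist–Benary-type) course known for bromomalonates and 2-hydroxybenzophenones, and the adduct cannot dehydrate to a benzofuran because the carbon next to the carbinol bears no hydrogen; its two stereocentres are uncontrolled, which is harmless because step 10 ionises one of them.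

Step 10
Reactants: 20 dihydrofuranol aldol adduct
Product: 21 racemic cis-fused C3 benzyl ester
Conditions: CF3CO2H, CH2Cl2, 0 °C to rt
Reagents that add atoms: none
Why: In this acid-mediated SN1 etherification the doubly benzylic tertiary alcohol ionises to a cation that has no adjacent hydrogen to lose, the MOM acetal is cleaved, and the freed phenol oxygen closes the six-membered ring C reversibly, so that only the cis-fused racemate with the ester syn to the C2 aryl group can form.

Step 11
Reactants: 21 racemic cis-fused C3 benzyl ester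
Product: 24 racemic 3-deoxy compound (cis-fused; H3 syn to the C2 aryl group), via keto acid 22 (not isolated), via enol 23 (not isolated)
Conditions: H2 (1 atm), Pd/C, THF–EtOAc, rt; filtration; 30 °C under argon until CO2 loss ends; used at once
Reagents that add atoms: none
Why: Hydrogenolysis frees the five phenols and the β-keto acid, which loses CO2 through the usual cyclic transition state, and ketonisation of the enol by protonation of C3 on the convex face, syn to the C2 aryl group, gives the cis-fused racemate under neutral conditions in which base- or acid-induced opening to the benzofuran is not triggered.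

Step 12
Reactants: 24 racemic 3-deoxy compound; 25 dioxygen
Product: 26 target CNP0314633.1, (2R,3S)
Conditions: engineered flavanone 3-hydroxylase variant (clarified lysate), FeSO4, 2-oxoglutaric acid disodium salt, sodium ascorbate, catalase, air, MES buffer pH 6.5, DMSO (10% v/v), 25 °C, stopped near half conversion; EtOAc extraction, reversed-phase chromatography
Reagents that add atoms: dioxygen, O=O
Why: Proposed new method: the divalent iron centre of the enzyme binds 2-oxoglutarate and O2, oxidative decarboxylation gives a tetravalent iron-oxo species that abstracts the C3 hydrogen, and rebound of the iron-bound hydroxyl to the same face forms the C3–O bond with retention, the only outcome the cis-fused bicycle allows. The closest known reaction is the C3 hydroxylation of (2S)-flavanones by plant flavanone 3-hydroxylases, which likewise removes the C3 hydrogen anti to the large C2 substituent; here that position is taken by the C8′ aryl group of the lower flavonol while the 4-hydroxyphenyl ring sits where the flavanone C2 hydrogen would be, so the pocket must be enlarged by engineering. No ring is closed. Both stereocentres of the product come from the substrate enantiomer that the active site accepts, (2R,3S)-24: C2 is untouched and C3 keeps its configuration through rebound, so the enzyme's discrimination between the enantiomers (kinetic resolution, at most half of 24 converted) sets the absolute configuration. The step needs enantiomer selection and site selectivity for C3–H over the phenols and the other C–H bonds; binding of the 5,7-dihydroxychromanone part with its C4 carbonyl, as in natural substrates, places C3–H over the iron, and this cofactor chemistry does not oxidise phenols. The (2S,3R) half of 24 is left unchanged or decays irreversibly to the achiral benzofuran and is removed by chromatography.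

Compound list
1 | kaempferol (3,5,7-trihydroxy-2-(4-hydroxyphenyl)-4H-chromen-4-one) | O=c1c(O)c(-c2ccc(O)cc2)oc2cc(O)cc(O)c12 | starting material
2 | benzyl bromide | BrCc1ccccc1 | starting material
3 | tetra-O-benzylkaempferol (3,5,7-tris(benzyloxy)-2-[4-(benzyloxy)phenyl]-4H-chromen-4-one) | O=c1c(OCc2ccccc2)c(-c2ccc(OCc3ccccc3)cc2)oc2cc(OCc3ccccc3)cc(OCc3ccccc3)c12 | intermediate
4 | iodine | II | starting material
5 | 8-iodo-tetra-O-benzylkaempferol (3,5,7-tris(benzyloxy)-2-[4-(benzyloxy)phenyl]-8-iodo-4H-chromen-4-one) | O=c1c(OCc2ccccc2)c(-c2ccc(OCc3ccccc3)cc2)oc2c(I)c(OCc3ccccc3)cc(OCc3ccccc3)c12 | intermediate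
6 | 4-(benzyloxy)phenylboronic acid | OB(O)c1ccc(OCc2ccccc2)cc1 | starting material
7 | carbon monoxide | [C-]#[O+] | starting material
8 | 8-[4-(benzyloxy)benzoyl]-3,5,7-tris(benzyloxy)-2-[4-(benzyloxy)phenyl]-4H-chromen-4-one | O=c1c(OCc2ccccc2)c(-c2ccc(OCc3ccccc3)cc2)oc2c(C(=O)c3ccc(OCc4ccccc4)cc3)c(OCc3ccccc3)cc(OCc3ccccc3)c12 | intermediate
9 | 8-[4-(benzyloxy)benzoyl]-3-(benzyloxy)-2-[4-(benzyloxy)phenyl]-5,7-dihydroxy-4H-chromen-4-one | O=c1c(OCc2ccccc2)c(-c2ccc(OCc3ccccc3)cc2)oc2c(C(=O)c3ccc(OCc4ccccc4)cc3)c(O)cc(O)c12 | intermediate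
10 | 2′,4′,6′-trihydroxyacetophenone (1-(2,4,6-trihydroxyphenyl)ethan-1-one) | CC(=O)c1c(O)cc(O)cc1O | starting material
11 | 1-[2,4-bis(benzyloxy)-6-hydroxyphenyl]ethan-1-one | CC(=O)c1c(O)cc(OCc2ccccc2)cc1OCc1ccccc1 | intermediate
12 | chloromethyl methyl ether | COCCl | starting material
13 | 1-[2,4-bis(benzyloxy)-6-(methoxymethoxy)phenyl]ethan-1-one | CC(=O)c1c(OCOC)cc(OCc2ccccc2)cc1OCc1ccccc1 | intermediate
14 | dibenzyl carbonate | O=C(OCc1ccccc1)OCc1ccccc1 | starting material
15 | benzyl 3-[2,4-bis(benzyloxy)-6-(methoxymethoxy)phenyl]-3-oxopropanoate | O=C(CC(=O)OCc1ccccc1)c1c(OCOC)cc(OCc2ccccc2)cc1OCc1ccccc1 | intermediate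
16 | N-bromosuccinimide | O=C1CCC(=O)N1Br | starting material
17 | sodium enolate of 15 (enolate geometry not specified) | [Na+].[O-]C(=CC(=O)OCc1ccccc1)c1c(OCOC)cc(OCc2ccccc2)cc1OCc1ccccc1 | intermediate (not isolated)
18 | benzyl 2-bromo-3-[2,4-bis(benzyloxy)-6-(methoxymethoxy)phenyl]-3-oxopropanoate (racemic) | O=C(C(Br)C(=O)OCc1ccccc1)c1c(OCOC)cc(OCc2ccccc2)cc1OCc1ccccc1 | intermediate
19 | benzyl 2-({8-[4-(benzyloxy)benzoyl]-3-(benzyloxy)-2-[4-(benzyloxy)phenyl]-5-hydroxy-4-oxo-4H-chromen-7-yl}oxy)-3-[2,4-bis(benzyloxy)-6-(methoxymethoxy)phenyl]-3-oxopropanoate (racemic) | O=c1c(OCc2ccccc2)c(-c2ccc(OCc3ccccc3)cc2)oc2c(C(=O)c3ccc(OCc4ccccc4)cc3)c(OC(C(=O)OCc3ccccc3)C(=O)c3c(OCOC)cc(OCc4ccccc4)cc3OCc3ccccc3)cc(O)c12 | intermediate (not isolated)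
20 | benzyl 8-[2,4-bis(benzyloxy)-6-(methoxymethoxy)benzoyl]-3-(benzyloxy)-2,9-bis[4-(benzyloxy)phenyl]-5,9-dihydroxy-4-oxo-8,9-dihydro-4H-furo[2,3-h]chromene-8-carboxylate (two racemic diastereomers; configuration at C8 and C9 unspecified) | O=c1c(OCc2ccccc2)c(-c2ccc(OCc3ccccc3)cc2)oc2c3c(cc(O)c12)OC(C(=O)OCc1ccccc1)(C(=O)c1c(OCOC)cc(OCc2ccccc2)cc1OCc1ccccc1)C3(O)c1ccc(OCc2ccccc2)cc1 | intermediate
21 | racemic cis-fused C3 benzyl ester, rac-(2R,3S), one enantiomer drawn: benzyl 5,7-bis(benzyloxy)-2-[4-(benzyloxy)phenyl]-4-oxochromane-3-carboxylate whose C2 is bonded to C8′ and whose C3 is bonded to O7′ of 3′-(benzyloxy)-5′-hydroxy-2′-[4-(benzyloxy)phenyl]chromen-4′-one; ester syn to the C2 aryl group | O=C1c2c(OCc3ccccc3)cc(OCc3ccccc3)cc2O[C@]2(c3ccc(OCc4ccccc4)cc3)c3c(cc(O)c4c(=O)c(OCc5ccccc5)c(-c5ccc(OCc6ccccc6)cc5)oc34)O[C@]12C(=O)OCc1ccccc1 | intermediate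
22 | racemic keto acid, rac-(2R,3S), one enantiomer drawn: the C3 carboxylic acid of 24 with all phenols free | O=C1c2c(O)cc(O)cc2O[C@]2(c3ccc(O)cc3)c3c(cc(O)c4c(=O)c(O)c(-c5ccc(O)cc5)oc34)O[C@]12C(=O)O | intermediate (not isolated)
23 | racemic enol, (2R) enantiomer drawn: the C3=C4 enol (4-hydroxy-2H-chromene form) of 24 | OC1=C2Oc3cc(O)c4c(=O)c(O)c(-c5ccc(O)cc5)oc4c3[C@@]2(c2ccc(O)cc2)Oc2cc(O)cc(O)c12 | intermediate (not isolated)
24 | racemic 3-deoxy compound, rac-(2R,3S), reactive (2R,3S) enantiomer drawn: 5,7-dihydroxy-2-(4-hydroxyphenyl)chroman-4-one fused through C2–C8′ and C3–O7′ to kaempferol; cis ring fusion, H3 syn to the C2 aryl group | O=C1c2c(O)cc(O)cc2O[C@]2(c3ccc(O)cc3)c3c(cc(O)c4c(=O)c(O)c(-c5ccc(O)cc5)oc34)O[C@H]12 | intermediate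
25 | dioxygen | O=O | starting material
26 | CNP0314633.1, (2R,3S): the 3-hydroxy derivative of 24, 3-OH syn to the C2 aryl group | O=C1c2c(O)cc(O)cc2O[C@]2(c3ccc(O)cc3)c3c(cc(O)c4c(=O)c(O)c(-c5ccc(O)cc5)oc34)O[C@]12O | target

Total step count: 12. Longest linear sequence: 8 steps (steps 1–4 and 9–12); steps 5–8 make the second fragment.

Steps most likely to fail

Step 12 (labelled). The engineered enzyme may fail to bind the bulky substrate, may discriminate the enantiomers poorly, or may be outrun by non-enzymatic ring-opening of 24 in the buffer. The fallback uses known chemistry, sets out from 20 and returns to the route at 26. Krapcho dealkoxycarbonylation of 20 (LiCl, DMSO, 130 °C) removes the benzyl ester, and the enolate so formed expels hydroxide to give the protected 2-aroylbenzofuran F1. HCl in MeOH–THF removes the MOM acetal to give the ortho-hydroxyaroyl benzofuran F2. Dimethyldioxirane (one equivalent, acetone, 0 °C) should epoxidise the furan C8=C9 bond to the epoxide F3, which the neighbouring phenol opens at the benzylic carbon with inversion to give the cis-fused benzyl-protected racemic 3-hydroxy compound F4. Hydrogenolysis (H2, Pd/C) gives the racemic target F5, and preparative HPLC on a chiral stationary phase delivers 26.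

Step 11. Hydrogenolytic loss of the benzylic C2–O1 bond, over-reduction, or opening of the enol or of 24 to the benzofuran before isolation may erode the material. The fallback sets out from 21 and returns at 24. Non-reductive Lewis-acid debenzylation (BCl3, pentamethylbenzene as cation scavenger, CH2Cl2, −78 °C, then a pH 5 aqueous quench) cleaves the ethers and the ester to the C3-blocked acid 22, which tolerates these conditions because it has no hydrogen at C3. The acid is then decarboxylated in dry THF at the lowest workable temperature and the solution of 24 is passed straight to step 12. This fallback makes no new compound (F0).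

Step 9. Halogen transfer instead of O-alkylation at the two hindered centres, an aldol equilibrium that does not favour the congested adduct, or base-induced loss of the ester with aromatisation may intervene. The fallback sets out from 15 and returns at 21. Diazo transfer (4-acetamidobenzenesulfonyl azide, Et3N, MeCN) gives the diazo keto ester F6. Rh2(OAc)4-catalysed carbenoid O–H insertion into the 7-OH of 9 (CH2Cl2, rt) then gives the aryloxy keto ester 19, this time isolated. CF3CO2H in CH2Cl2 effects the enol aldol addition to the diaryl ketone, MOM loss and ring closure in one operation to give 21.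

Further compounds
F1 | step 12 | 8-[2,4-bis(benzyloxy)-6-(methoxymethoxy)benzoyl]-3-(benzyloxy)-2,9-bis[4-(benzyloxy)phenyl]-5-hydroxy-4H-furo[2,3-h]chromen-4-one | O=c1c(OCc2ccccc2)c(-c2ccc(OCc3ccccc3)cc2)oc2c3c(cc(O)c12)oc(C(=O)c1c(OCOC)cc(OCc2ccccc2)cc1OCc1ccccc1)c3-c1ccc(OCc2ccccc2)cc1
F2 | step 12 | 8-[2,4-bis(benzyloxy)-6-hydroxybenzoyl]-3-(benzyloxy)-2,9-bis[4-(benzyloxy)phenyl]-5-hydroxy-4H-furo[2,3-h]chromen-4-one | O=c1c(OCc2ccccc2)c(-c2ccc(OCc3ccccc3)cc2)oc2c3c(cc(O)c12)oc(C(=O)c1c(O)cc(OCc2ccccc2)cc1OCc1ccccc1)c3-c1ccc(OCc2ccccc2)cc1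
F3 | step 12 | 8,9-epoxide of F2 (racemic; oxirane across C8 and C9 of the furan ring) | O=c1c(OCc2ccccc2)c(-c2ccc(OCc3ccccc3)cc2)oc2c3c(cc(O)c12)OC1(C(=O)c2c(O)cc(OCc4ccccc4)cc2OCc2ccccc2)OC31c1ccc(OCc2ccccc2)cc1
F4 | step 12 | benzyl-protected racemic 3-hydroxy compound, rac-(2R,3S), one enantiomer drawn (26 with benzyl ethers at O5, O7, ring B O4, O3′ and ring B′ O4; 5′-OH free) | O=C1c2c(OCc3ccccc3)cc(OCc3ccccc3)cc2O[C@]2(c3ccc(OCc4ccccc4)cc3)c3c(cc(O)c4c(=O)c(OCc5ccccc5)c(-c5ccc(OCc6ccccc6)cc5)oc34)O[C@]12O
F5 | step 12 | racemic target, rac-(2R,3S), one enantiomer drawn (26 with its enantiomer) | O=C1c2c(O)cc(O)cc2O[C@]2(c3ccc(O)cc3)c3c(cc(O)c4c(=O)c(O)c(-c5ccc(O)cc5)oc34)O[C@]12O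
F0 | step 11 | none | none
F6 | step 9 | benzyl 2-diazo-3-[2,4-bis(benzyloxy)-6-(methoxymethoxy)phenyl]-3-oxopropanoate | O=C(C(=[N+]=[N-])C(=O)OCc1ccccc1)c1c(OCOC)cc(OCc2ccccc2)cc1OCc1ccccc1
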